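**Retrosynthetic overview**

1. The target, a 3-aryl-5-methoxy-4,7-diphenylbenzofuran-2,6-dione quinone methide, is traced back by debenzylation and O-methylation to its O-benzyl 5-hydroxy analogue.
2. Key disconnection: the C6–C7 and C4=C5 bonds of the carbocycle (ring B) are cut together. This releases C5–C6 as dimethyl oxalate and leaves a 3-aryl-4-benzyl-5-benzylidenebutenolide. In the forward direction methoxide opens the lactone (ring A), a double Claisen condensation builds ring B at the final oxidation level, and ring A recloses.
3. Enabling feature: C5(OMe)–C6(=O) of ring B is an intact oxalyl unit flanked by the phenyl-bearing carbons C4 and C7. C4 is the γ-carbon of the C2(=O)–C3=C3a enoate of ring A, and C7 is the α-carbon of the C7a ketone that is masked as the enol lactone. Both are therefore latent benzylic carbanions, 1,4-related across C3a–C7a, and the quinone methide is simply the enol-lactone form of the triketone they give with an oxalate.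
4. The ylidenebutenolide comes from a 3-aryl-4-benzylbutenolide and benzaldehyde (vinylogous aldol condensation). The butenolide comes from [4-(benzyloxy)phenyl]acetic acid and 1-bromo-3-phenylpropan-2-one (esterification, intramolecular Knoevenagel condensation).
5. Ring order: ring A (furanone) in step 1; ring B (carbocycle) in step 3, with ring A opened and reclosed in the same operation.

Key step: step 3

Remark on the chemistry: the target is achiral and is handled as the drawn 5-methoxy-6-oxo quinone methide tautomer with a free 4-hydroxyphenyl group. The four starting materials are taken as commercial. The phenol is carried as its benzyl ether so that the O-methylation in step 4 has only one acidic hydroxyl to address.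

**Route**

Step 1
Reactants: 1 [4-(benzyloxy)phenyl]acetic acid; 2 1-bromo-3-phenylpropan-2-one
Product: 4 4-benzyl-3-[4-(benzyloxy)phenyl]furan-2(5H)-one, via oxoalkyl ester 3 (not isolated)
Conditions: Et3N, MeCN, rt; then DBU, 0 °C to rt
Reagents that add atoms: none
Why: Carboxylate O-alkylation by the α-bromo ketone should give the 2-oxoalkyl ester 3, and DBU should then effect an intramolecular Knoevenagel-type aldol condensation of the arylacetate methylene onto the ketone, with dehydration to the conjugated 3,4-disubstituted butenolide; no stereocentre is formed.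

Step 2
Reactants: 4 4-benzyl-3-[4-(benzyloxy)phenyl]furan-2(5H)-one; 5 benzaldehyde
Product: 8 (5Z)-4-benzyl-5-benzylidene-3-[4-(benzyloxy)phenyl]furan-2(5H)-one, via silyloxyfuran 6 (not isolated), via silyl aldol adduct 7 (not isolated)
Conditions: TBSOTf, iPr2NEt, CH2Cl2, 0 °C to rt; then DBU, rt
Reagents that add atoms: none
Why: Soft enolisation at C5 should give the aromatic 2-silyloxyfuran 6, which should add to benzaldehyde at C5 in a vinylogous Mukaiyama aldol reaction, and DBU should then eliminate silanolate (E1cB) to the conjugated ylidenebutenolide, expected as the Z isomer because the phenyl group avoids the C4 benzyl group; the alkene geometry is of no consequence because it is erased in step 3.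

Step 3
Reactants: 8 (5Z)-4-benzyl-5-benzylidene-3-[4-(benzyloxy)phenyl]furan-2(5H)-one; 9 dimethyl oxalate
Product: 13 3-[4-(benzyloxy)phenyl]-5-hydroxy-4,7-diphenyl-1-benzofuran-2,6-dione, via ring-opened keto ester 10 (not isolated), via oxalyl keto diester 11 (not isolated), via seco hydroxy ester 12 (not isolated)
Conditions: NaOMe (6 equiv), 9 (5 equiv), THF–MeOH, 0 °C (slow addition of 8) to 60 °C; 1 M HCl; then TsOH·H2O (cat.), PhMe, reflux
Reagents that add atoms: none
Why: Methoxide should open the enol lactone of 8 to the enolate of keto ester 10, whose benzylic ketone α-carbon (future C7) is acylated by dimethyl oxalate (Claisen condensation, C6–C7 bond) to give 11; a second deprotonation at the benzylic CH2 in the γ-position of the unsaturated ester (future C4) gives a vinylogous enolate that attacks the remaining oxalate ester (Dieckmann-type, C4–C5 bond), and enolisation of the resulting 1,2,4-triketone gives the C4=C5 enol of 12, which is already at the quinone methide oxidation level so that no oxidant is needed. The closest known reaction type is the double Claisen annulation of dialkyl oxalates with 1,4-related bis-pronucleophiles (oxalate with dibenzyl ketone or with hex-3-enedioates), here combined with alkoxide opening of an enol lactone. Ring B closes by a 6-(enolendo)-exo-trig attack of the vinylogous enolate carbon on the ester carbonyl, and ring A recloses under acid by 5-exo-trig addition–elimination of the C7a hydroxyl on the methyl ester. No stereocentre is formed; the geometry of the exocyclic C3=C3a bond can equilibrate through the push–pull polyenol and is fixed by lactonisation of the Z isomer. The step needs C- over O-acylation, and it needs interception of the ketone enolate by oxalate ahead of its intramolecular Claisen attack on the enoate ester, which would give a cyclopent-4-ene-1,3-dione; the first should be secured by reversibility, since only double C-acylation ends in a fully conjugated polyenolate, and the second by the tetrasubstituted, conjugated and therefore poorly electrophilic enoate ester, by the excess of the far more electrophilic oxalate and by slow addition of 8 at 0 °C. The 1,4-relationship of the two benzylic carbons across C3a–C7a ensures that the oxalate can only be spanned as a six-membered ring carrying its oxygens at C5 and C6.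

Step 4
Reactants: 13 3-[4-(benzyloxy)phenyl]-5-hydroxy-4,7-diphenyl-1-benzofuran-2,6-dione
Product: 14 3-[4-(benzyloxy)phenyl]-5-methoxy-4,7-diphenyl-1-benzofuran-2,6-dione
Conditions: Me2SO4, K2CO3, acetone, rt
Reagents that add atoms: dimethyl sulfate, COS(=O)(=O)OC
Why: The 5-hydroxyl is a doubly vinylogous acid (conjugated through C4=C3a–C3 to the lactone carbonyl and flanked by the C6 ketone) and the only acidic site, so its potassium salt should undergo Williamson-type O-methylation by the hard electrophile at O5, while C-methylation is blocked at the fully substituted C3 and C4 and alkylation at the lactone carbonyl oxygen would sacrifice the lactone.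

Step 5
Reactants: 14 3-[4-(benzyloxy)phenyl]-5-methoxy-4,7-diphenyl-1-benzofuran-2,6-dione
Product: 16 3-(4-hydroxyphenyl)-5-methoxy-4,7-diphenyl-1-benzofuran-2,6-dione, via leuco benzofuranone 15 (not isolated)
Conditions: H2 (1 atm), 10% Pd/C, EtOAc–THF, rt; filter; then DDQ (1 equiv), THF, 0 °C
Reagents that add atoms: none
Why: Hydrogenolysis of the benzyl aryl ether over Pd/C should be accompanied by 1,6-reduction of the quinone methide to the benzenoid leuco lactone 15 (a stable end point that guards against over-reduction), and DDQ dehydrogenation of this para-hydroxybenzylic lactone (hydride abstraction from C3, loss of a phenolic proton) should restore the quinone methide, the transient racemic C3 centre of 15 being destroyed again.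

**Compound list**

1 | [4-(benzyloxy)phenyl]acetic acid | OC(=O)Cc1ccc(OCc2ccccc2)cc1 | starting material
2 | 1-bromo-3-phenylpropan-2-one | BrCC(=O)Cc1ccccc1 | starting material
3 | 2-oxo-3-phenylpropyl [4-(benzyloxy)phenyl]acetate (not isolated) | O=C(Cc1ccc(OCc2ccccc2)cc1)OCC(=O)Cc1ccccc1 | intermediate
4 | 4-benzyl-3-[4-(benzyloxy)phenyl]furan-2(5H)-one | O=C1OCC(Cc2ccccc2)=C1c1ccc(OCc2ccccc2)cc1 | intermediate
5 | benzaldehyde | O=Cc1ccccc1 | starting material
6 | {[4-benzyl-3-[4-(benzyloxy)phenyl]furan-2-yl]oxy}(tert-butyl)dimethylsilane (not isolated) | CC(C)(C)[Si](C)(C)Oc1occ(Cc2ccccc2)c1-c1ccc(OCc2ccccc2)cc1 | intermediate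
7 | 4-benzyl-3-[4-(benzyloxy)phenyl]-5-{[tert-butyl(dimethyl)silyl]oxy(phenyl)methyl}furan-2(5H)-one (racemic mixture of diastereomers, not isolated) | CC(C)(C)[Si](C)(C)OC(c1ccccc1)C1OC(=O)C(c2ccc(OCc3ccccc3)cc2)=C1Cc1ccccc1 | intermediate
8 | (5Z)-4-benzyl-5-benzylidene-3-[4-(benzyloxy)phenyl]furan-2(5H)-one | O=C1O/C(=C\c2ccccc2)C(Cc2ccccc2)=C1c1ccc(OCc2ccccc2)cc1 | intermediate
9 | dimethyl oxalate | COC(=O)C(=O)OC | starting material
10 | methyl (2Z)-3-benzyl-2-[4-(benzyloxy)phenyl]-4-oxo-5-phenylpent-2-enoate (not isolated) | COC(=O)/C(c1ccc(OCc2ccccc2)cc1)=C(/Cc1ccccc1)C(=O)Cc1ccccc1 | intermediate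
11 | dimethyl (2Z)-3-benzyl-2-[4-(benzyloxy)phenyl]-4,6-dioxo-5-phenylhept-2-enedioate (racemic, largely enolised, not isolated) | COC(=O)/C(c1ccc(OCc2ccccc2)cc1)=C(/Cc1ccccc1)C(=O)C(c1ccccc1)C(=O)C(=O)OC | intermediate
12 | methyl (2Z)-[4-(benzyloxy)phenyl](2,5-dihydroxy-4-oxo-3,6-diphenylcyclohexa-2,5-dien-1-ylidene)acetate (not isolated) | COC(=O)/C(c1ccc(OCc2ccccc2)cc1)=C1\C(O)=C(c2ccccc2)C(=O)C(O)=C1c1ccccc1 | intermediate
13 | 3-[4-(benzyloxy)phenyl]-5-hydroxy-4,7-diphenyl-1-benzofuran-2,6-dione | OC1=C(c2ccccc2)C2=C(c3ccc(OCc4ccccc4)cc3)C(=O)OC2=C(c2ccccc2)C1=O | intermediate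
14 | 3-[4-(benzyloxy)phenyl]-5-methoxy-4,7-diphenyl-1-benzofuran-2,6-dione | COC1=C(c2ccccc2)C2=C(c3ccc(OCc4ccccc4)cc3)C(=O)OC2=C(c2ccccc2)C1=O | intermediate
15 | 6-hydroxy-3-(4-hydroxyphenyl)-5-methoxy-4,7-diphenyl-1-benzofuran-2(3H)-one (racemic, not isolated) | COc1c(O)c(-c2ccccc2)c2OC(=O)C(c3ccc(O)cc3)c2c1-c1ccccc1 | intermediate
16 | 3-(4-hydroxyphenyl)-5-methoxy-4,7-diphenyl-1-benzofuran-2,6-dione (CNP0282683.0) | COC1=C(c2ccccc2)C2=C(c3ccc(O)cc3)C(=O)OC2=C(c2ccccc2)C1=O | target

**Step count**

Total step count: 5. Longest linear sequence: 5 steps (1 and 2 to 4, 8, 13, 14, 16).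

**Steps most likely to fail**

First, step 3 (key step). After methoxide opens the lactone, the ketone enolate may cyclise onto its own ester (intramolecular Claisen condensation to a cyclopent-4-ene-1,3-dione, a known base-induced rearrangement of ylidenebutenolides) before the oxalate intercepts it. The second, vinylogous Claisen condensation may also stall at the mono-oxalyl stage, or relactonisation may remain incomplete.

The fallback sets out from compound 1 and comes back to the route at compound 14, so it replaces steps 3 and 4. It follows the presumed biosynthesis, in which a terphenylquinone is annulated with an arylacetate unit. Commercial 2,5-diphenyl-1,4-benzoquinone would be dibrominated (Br2, AcOH) to 2,5-dibromo-3,6-diphenylcyclohexa-2,5-diene-1,4-dione F1. Addition–elimination with NaOMe in MeOH should give 2,5-dimethoxy-3,6-diphenylcyclohexa-2,5-diene-1,4-dione F2. Hydrolysis of one vinylogous ester (NaOH, 1 equiv, aqueous dioxane, then HCl; the resulting anion resists a second hydrolysis) should give 2-hydroxy-5-methoxy-3,6-diphenylcyclohexa-2,5-diene-1,4-dione F3. Steglich esterification of F3 with acid 1 (DCC, DMAP, CH2Cl2) should give 4-methoxy-3,6-dioxo-2,5-diphenylcyclohexa-1,4-dien-1-yl [4-(benzyloxy)phenyl]acetate F4. An intramolecular Knoevenagel condensation of the arylacetate methylene onto the neighbouring quinone carbonyl (TiCl4, Et3N, CH2Cl2, 0 °C to rt), with loss of water, should then close the lactone ring and give 14.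

Second, step 2. Enolisation and silylation may take place at the benzylic CH2 on C4 instead of at C5, so that the aldol addition occurs at the wrong carbon, and the β-elimination may stall at the silyl aldol stage.

The fallback sets out from compound 1 and comes back at compound 8. It installs the benzylidene group first and the C4 benzyl group last. Acid 1 would be esterified (MeOH, cat. H2SO4) to methyl [4-(benzyloxy)phenyl]acetate F5. Tandem transesterification and Dieckmann condensation with methyl glycolate (KOtBu, DMF) should give the tetronic acid 3-[4-(benzyloxy)phenyl]-4-hydroxyfuran-2(5H)-one F6. Aldol addition of its dianion (LiN(iPr)2, THF, −78 °C) to benzaldehyde 5, followed by acid-induced dehydration, should give the pulvinone (5Z)-5-benzylidene-3-[4-(benzyloxy)phenyl]-4-hydroxyfuran-2(5H)-one F7. Tf2O and Et3N should convert it into (2Z)-2-benzylidene-4-[4-(benzyloxy)phenyl]-5-oxo-2,5-dihydrofuran-3-yl trifluoromethanesulfonate F8. Negishi coupling with BnZnBr (Pd(PPh3)4, THF) should then give 8, with the regiochemistry fixed by the position of the triflate.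

Third, step 5. The methoxy group at C5 may be lost by hydrogenolysis or hydrolysis of the vinylogous ester, debenzylation may stop short because the strongly adsorbing dye poisons the catalyst, or the free phenol may be over-oxidised in the DDQ stage.

The fallback sets out from compound 13 and comes back at compound 16. It removes the benzyl group without reduction before the methyl group is introduced. BBr3 (CH2Cl2, −78 to 0 °C) should cleave the benzyl ether of 13, which carries no methyl ether at this stage, and give 5-hydroxy-3-(4-hydroxyphenyl)-4,7-diphenyl-1-benzofuran-2,6-dione F9. A Fischer-type, acid-catalysed enol etherification (MeOH, HC(OMe)3, cat. H2SO4, reflux) should then methylate only the vinylogous-acid hydroxyl at C5, by addition–elimination at carbon, a pathway that is not open to the phenol, and give 16.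

**Further compounds**

F1 | step 3 | 2,5-dibromo-3,6-diphenylcyclohexa-2,5-diene-1,4-dione | O=C1C(Br)=C(c2ccccc2)C(=O)C(Br)=C1c1ccccc1
F2 | step 3 | 2,5-dimethoxy-3,6-diphenylcyclohexa-2,5-diene-1,4-dione | COC1=C(c2ccccc2)C(=O)C(OC)=C(c2ccccc2)C1=O
F3 | step 3 | 2-hydroxy-5-methoxy-3,6-diphenylcyclohexa-2,5-diene-1,4-dione | COC1=C(c2ccccc2)C(=O)C(O)=C(c2ccccc2)C1=O
F4 | step 3 | 4-methoxy-3,6-dioxo-2,5-diphenylcyclohexa-1,4-dien-1-yl [4-(benzyloxy)phenyl]acetate | COC1=C(c2ccccc2)C(=O)C(OC(=O)Cc2ccc(OCc3ccccc3)cc2)=C(c2ccccc2)C1=O
F5 | step 2 | methyl [4-(benzyloxy)phenyl]acetate | COC(=O)Cc1ccc(OCc2ccccc2)cc1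
F6 | step 2 | 3-[4-(benzyloxy)phenyl]-4-hydroxyfuran-2(5H)-one | O=C1OCC(O)=C1c1ccc(OCc2ccccc2)cc1
F7 | step 2 | (5Z)-5-benzylidene-3-[4-(benzyloxy)phenyl]-4-hydroxyfuran-2(5H)-one | O=C1O/C(=C\c2ccccc2)C(O)=C1c1ccc(OCc2ccccc2)cc1
F8 | step 2 | (2Z)-2-benzylidene-4-[4-(benzyloxy)phenyl]-5-oxo-2,5-dihydrofuran-3-yl trifluoromethanesulfonate | O=C1O/C(=C\c2ccccc2)C(OS(=O)(=O)C(F)(F)F)=C1c1ccc(OCc2ccccc2)cc1
F9 | step 5 | 5-hydroxy-3-(4-hydroxyphenyl)-4,7-diphenyl-1-benzofuran-2,6-dione | OC1=C(c2ccccc2)C2=C(c3ccc(O)cc3)C(=O)OC2=C(c2ccccc2)C1=O
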